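(The earlier runs and the new flask are simulated with constants of no real substance.)

Target plus starting material holds steady in the south run, 90.5% at the first reading and 90.1% at the last, while target climbs and falls back. So these two exchange, and the missing 10.0%, which matches the protic impurity measured against the starting material, has left before the first reading.

| setting | south | flask |
|---|---|---|
| starting material | 0.50 M | 0.50 M |
| second substrate | 0.50 M | 0.500 M |
| coupling partner | 0.50 M | 0.500 M |
| protic impurity | 0.050 M | 0.0500 M |
| free catalyst | 1.2 mM | 2.5 mM |
| remark | run made earlier |  |
| time |  | 50 min |

south run (percent of the starting material charged)

| time / min | target / % | starting material / % |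
|---|---|---|
| 1.33 | 11.1 | 79.4 |
| 3.00 | 15.0 | 75.2 |
| 6.00 | 14.0 | 75.0 |
| 15.0 | 7.2 | 82.9 |

(scatter of a reading: 0.5 percentage points)

- the numbers in the tables scatter by 0.5 percentage points (one standard deviation)
- no earlier run changes the charge of free catalyst; that part of a forecast is a guess

- time up to 50 min at which target stands highest
- the amount of target, in percent of the starting material charged, at that time
- the first time at which target reaches 7.7%, in the same percent, in min

At any moment target gains at one rate and loses at another, and the peak is where the two are equal. I assume that free catalyst, a trace, enters both rates as a factor. Their ratio then drifts with composition and not with catalyst, so a flask walks the same road faster. One number carries south over to this flask: the clock factor, free catalyst charged here over free catalyst charged in south, 2.08, the south minutes that pass in one minute here (time normalisation by catalyst). No run varies the catalyst, so this is a guess.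

The height should stay near the highest south reading, 15.0%. The south peak lies between 3.00 min and 6.00 min, which puts this flask's peak between 1.44 min and 2.88 min; I commit to the middle, 2.16 min. A straight line to the first south reading reaches the asked level at 0.443 min here. Is one number enough? The early loss may keep its own clock, but in south it is over by 1.33 min, so I let the number stand.

The forecast says 3.8 min, 27.5% and 0.35 min, a height above mine, holding that more catalyst "should roughly double the flux".

This flask gives 2.05 min, 15.5% and 0.420 min.

    starting material + protic impurity → quenched substrate (k = 3.50 M⁻¹ s⁻¹)
    coupling partner + catalyst intermediate A ⇌ free catalyst + target (K = 0.370, k = 8.20 M⁻¹ s⁻¹)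
    coupling partner + catalyst intermediate B → free catalyst + second product (k = 5.60 M⁻¹ s⁻¹)
    starting material + free catalyst ⇌ catalyst intermediate A (K = 2.40 M⁻¹, k = 6.20 M⁻¹ s⁻¹)
    second substrate + free catalyst ⇌ catalyst intermediate B (K = 15.0 M⁻¹, k = 4.50 M⁻¹ s⁻¹)

The largest single effect on this flask's best, though not the whole of what holds it down, is the way back from catalyst intermediate A to starting material and free catalyst: the run without that way back reaches 59.1% against 15.5%. On the south clock the best time of this flask lies at 4.26 min, between the two highest south readings, and this flask's 11.0% at 5.00 min lies at 10.4 min, between the south readings of 14.0% and 7.2%.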